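Ring A is introduced last, as a 3,5-bis(benzyloxy)benzyne annulated onto an open-chain anti-aldol unit. The key step exploits the adjacent ring-A carbons C4a and C8a of the chromanone. One fluoride-triggered operation joins O1 to C8a and C4 to C4a and closes ring C; the C5 oxygen of the aryne steers the oxygen to C8a and the carbanion to C4a. The precursor is a methyl (2S,3R)-3-hydroxy-2,3-diarylpropanoate that already carries C2, C3 and the complete benzyl-protected flavone. It comes from an Evans magnesium anti-aldol reaction of an N-arylacetyl oxazolidinone, itself made by palladium enolate arylation of a 3'-bromoflavone. Global hydrogenolysis finishes the synthesis.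

Key step: step 9

Assumptions: compounds 1, 2, 5, 9 and 13 are taken as purchasable; the magnesium anti-aldol is assumed to follow the chelated-enolate facial sense (attack anti to the auxiliary benzyl group), so that the (R)-auxiliary gives the (2S,3R) adduct, and the (S)-auxiliary would be used if the opposite sense were found.

Step 1
Reactants: 1 1-[2,4-bis(benzyloxy)-6-hydroxyphenyl]ethan-1-one; 2 4-(benzyloxy)-3-bromobenzaldehyde
Product: 3 (E)-1-[2,4-bis(benzyloxy)-6-hydroxyphenyl]-3-[4-(benzyloxy)-3-bromophenyl]prop-2-en-1-one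
Conditions: KOH, EtOH/THF, rt
Reagents that add atoms: none
Why: Claisen–Schmidt condensation, in which the methyl ketone enolate adds to the non-enolisable aldehyde and E1cB dehydration should give the (E)-chalcone while the hydrogen-bonded 2'-hydroxyl stays free for the next step.

Step 2
Reactants: 3 (E)-1-[2,4-bis(benzyloxy)-6-hydroxyphenyl]-3-[4-(benzyloxy)-3-bromophenyl]prop-2-en-1-one
Product: 4 5,7-bis(benzyloxy)-2-[4-(benzyloxy)-3-bromophenyl]-4H-chromen-4-one
Conditions: I2 (10 mol %), DMSO, 120 °C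
Reagents that add atoms: none
Why: Iodine-catalysed oxidative cyclisation of a 2'-hydroxychalcone (oxa-Michael closure, α-iodination and loss of HI, with DMSO as terminal oxidant) is the standard flavone synthesis and should tolerate the aryl benzyl ethers and the aryl bromide.

Step 3
Reactants: 4 5,7-bis(benzyloxy)-2-[4-(benzyloxy)-3-bromophenyl]-4H-chromen-4-one; 5 (R)-3-acetyl-4-benzyloxazolidin-2-one
Product: 8 (R)-4-benzyl-3-{2-[2-(benzyloxy)-5-(5,7-bis(benzyloxy)-4-oxo-4H-chromen-2-yl)phenyl]acetyl}oxazolidin-2-one, via lithium enolate 6 (not isolated), via chlorozinc enolate 7 (not isolated)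
Conditions: LiN(SiMe3)2, THF, −78 °C; ZnCl2, −78 °C to rt; then 4, Pd(dba)2 (5 mol %), P(t-Bu)3 (10 mol %), THF, rt to 50 °C
Reagents that add atoms: none
Why: Palladium-catalysed α-arylation of a zinc enolate (Negishi-type enolate coupling), in which zerovalent palladium inserts into the C–Br bond of 4, the weakly basic zinc enolate transmetalates and reductive elimination forms the aryl–CH2 bond without touching the chromone or the auxiliary stereocentre.

Step 4
Reactants: 8 (R)-4-benzyl-3-{2-[2-(benzyloxy)-5-(5,7-bis(benzyloxy)-4-oxo-4H-chromen-2-yl)phenyl]acetyl}oxazolidin-2-one; 9 4-(benzyloxy)benzaldehyde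
Product: 10 (R)-4-benzyl-3-[(2S,3R)-2-{2-(benzyloxy)-5-[5,7-bis(benzyloxy)-4-oxo-4H-chromen-2-yl]phenyl}-3-[4-(benzyloxy)phenyl]-3-(trimethylsilyloxy)propanoyl]oxazolidin-2-one
Conditions: MgCl2 (1 equiv), Et3N, TMSCl, EtOAc/CH2Cl2, rt
Reagents that add atoms: chlorotrimethylsilane (TMSCl), C[Si](C)(C)Cl
Why: Evans magnesium-halide-promoted direct anti-aldol reaction, in which MgCl2/Et3N soft-enolises the chelated imide to the Z-enolate, the aldehyde adds to the enolate face remote from the benzyl group of the (R)-auxiliary to set the α-carbon as S and the carbinol carbon as R (anti), and O-silylation makes the addition irreversible; minor diastereomers should be separable at this auxiliary-bearing stage.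

Step 5
Reactants: 10 the silylated anti-aldol imide from step 4
Product: 12 methyl (2S,3R)-2-{2-(benzyloxy)-5-[5,7-bis(benzyloxy)-4-oxo-4H-chromen-2-yl]phenyl}-3-[4-(benzyloxy)phenyl]-3-hydroxypropanoate, via hydroxy imide 11 (not isolated)
Conditions: MeMgBr (3 equiv) added to MeOH/CH2Cl2, 0 °C (MeOMgBr formed in the flask)
Reagents that add atoms: methanol (delivered as MeOMgBr), CO
Why: Magnesium methoxide transesterification of an aldol imide, in which the methanolic base first cleaves the labile O–SiMe3 group, the magnesium alkoxide then chelates and activates the exocyclic imide carbonyl, and methoxide displaces the oxazolidinone without a bond change at either stereocentre.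

Step 6
Reactants: 13 3,5-bis(benzyloxy)phenol
Product: 14 3,5-bis(benzyloxy)phenyl N-isopropylcarbamate
Conditions: i-PrNCO, Et3N (cat.), CH2Cl2, rt
Reagents that add atoms: isopropyl isocyanate, CC(C)N=C=O
Why: Amine-catalysed addition of the phenol to the isocyanate (carbamoylation) should give the N-isopropyl carbamate that serves as directing group and later as a mildly removable phenol mask.

Step 7
Reactants: 14 3,5-bis(benzyloxy)phenyl N-isopropylcarbamate
Product: 18 3,5-bis(benzyloxy)-2-(trimethylsilyl)phenyl N-isopropylcarbamate, via N-silyl carbamate 15 (not isolated), via aryllithium 16 (not isolated), via N,C-disilyl carbamate 17 (not isolated)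
Conditions: TMSOTf, TMEDA, Et2O, 0 °C to rt; n-BuLi, TMEDA, −78 °C; TMSCl, −78 °C to rt; aq. NaHSO4
Reagents that add atoms: chlorotrimethylsilane (TMSCl), C[Si](C)(C)Cl
Why: Directed ortho-metalation of the N-silylated carbamate made in the flask, in which n-BuLi/TMEDA removes the proton flanked by the carbamate and a benzyloxy group (the two such positions are equivalent), TMSCl quenches the aryllithium and the N–Si bond is lost on aqueous work-up.

Step 8
Reactants: 18 3,5-bis(benzyloxy)-2-(trimethylsilyl)phenyl N-isopropylcarbamate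
Product: 20 3,5-bis(benzyloxy)-2-(trimethylsilyl)phenyl trifluoromethanesulfonate, via silyl phenol 19 (not isolated)
Conditions: DBU, Et2NH, MeCN, 40 °C; then PhNTf2, rt
Reagents that add atoms: N-phenylbis(trifluoromethanesulfonimide) (PhNTf2), O=S(=O)(N(c1ccccc1)S(=O)(=O)C(F)(F)F)C(F)(F)F
Why: Base-induced E1cB cleavage of the N–H carbamate (Et2NH traps the isocyanate as a urea) should free the phenoxide, which is sulfonylated in the same flask to give the ortho-silylaryl triflate aryne precursor.

Step 9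
Reactants: 12 methyl (2S,3R)-2-{2-(benzyloxy)-5-[5,7-bis(benzyloxy)-4-oxo-4H-chromen-2-yl]phenyl}-3-[4-(benzyloxy)phenyl]-3-hydroxypropanoate; 20 3,5-bis(benzyloxy)-2-(trimethylsilyl)phenyl trifluoromethanesulfonate
Product: 22 (2R,3S)-5,7-bis(benzyloxy)-2-[4-(benzyloxy)phenyl]-3-{2-(benzyloxy)-5-[5,7-bis(benzyloxy)-4-oxo-4H-chromen-2-yl]phenyl}chroman-4-one, via aryne 21 (not isolated)
Conditions: 20 (1.5 equiv), CsF (3 equiv), THF/MeCN, rt
Reagents that add atoms: none
Why: Proposed new method: fluoride removes the SiMe3 group of 20 to give aryne 21, the fluoride-hydrogen-bonded secondary hydroxyl of 12 adds to the aryne carbon remote from the flanking benzyloxy group (O1–C8a), and the aryl anion so formed, which lies next to that benzyloxy group, attacks the methyl ester and expels methoxide (C4–C4a), so that methanol is the only fragment lost from 12. The closest known reaction type is the aryne annulation of methyl salicylates to xanthones (O-arylation followed by intramolecular acyl substitution), which is established for phenoxide nucleophiles but not for an aliphatic β-hydroxy ester. Ring C closes by 6-exo-trig addition of the aryl anion to the ester carbonyl. No stereocentre is created: C2 and C3 are carried over from 12, C2 takes part in no bond change, and C3, being α to the new ketone, can only relax toward the more stable trans diequatorial arrangement that it already has. The step needs regioselectivity, secured by the benzyloxy group next to the aryne bond, which distorts and polarises the aryne so that nucleophiles attack the distal carbon; it also needs O- over C-arylation and ring closure over protonation, secured by using the free alcohol with CsF (no naked alkoxide, hence little retro-aldol or ester enolate) and by the six-membered geometry of the acyl transfer.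

Step 10
Reactants: 22 (2R,3S)-5,7-bis(benzyloxy)-2-[4-(benzyloxy)phenyl]-3-{2-(benzyloxy)-5-[5,7-bis(benzyloxy)-4-oxo-4H-chromen-2-yl]phenyl}chroman-4-one
Product: 23 (2R,3S)-5,7-dihydroxy-2-(4-hydroxyphenyl)-3-[2-hydroxy-5-(5,7-dihydroxy-4-oxo-4H-chromen-2-yl)phenyl]chroman-4-one
Conditions: H2 (1 atm), 10% Pd/C, THF/MeOH, rt
Reagents that add atoms: none
Why: Catalytic hydrogenolysis of the six aryl benzyl ethers under neutral conditions should leave the chromone C2=C3 bond, both ketones and the two stereocentres untouched, because neither acid nor base is present to open ring C or enolise C3.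

Compound list
1 | 1-[2,4-bis(benzyloxy)-6-hydroxyphenyl]ethan-1-one | CC(=O)c1c(O)cc(OCc2ccccc2)cc1OCc1ccccc1 | starting material
2 | 4-(benzyloxy)-3-bromobenzaldehyde | O=Cc1ccc(OCc2ccccc2)c(Br)c1 | starting material
3 | (E)-1-[2,4-bis(benzyloxy)-6-hydroxyphenyl]-3-[4-(benzyloxy)-3-bromophenyl]prop-2-en-1-one | O=C(/C=C/c1ccc(OCc2ccccc2)c(Br)c1)c1c(O)cc(OCc2ccccc2)cc1OCc1ccccc1 | intermediate
4 | 5,7-bis(benzyloxy)-2-[4-(benzyloxy)-3-bromophenyl]-4H-chromen-4-one | O=c1cc(-c2ccc(OCc3ccccc3)c(Br)c2)oc2cc(OCc3ccccc3)cc(OCc3ccccc3)c12 | intermediate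
5 | (R)-3-acetyl-4-benzyloxazolidin-2-one | CC(=O)N1[C@H](Cc2ccccc2)COC1=O | starting material
6 | lithium enolate of 5 (formed in the flask, not isolated) | [Li]OC(=C)N1[C@H](Cc2ccccc2)COC1=O | intermediate
7 | chlorozinc enolate of 5, drawn carbon-bound (formed in the flask, not isolated) | Cl[Zn]CC(=O)N1[C@H](Cc2ccccc2)COC1=O | intermediate
8 | (R)-4-benzyl-3-{2-[2-(benzyloxy)-5-(5,7-bis(benzyloxy)-4-oxo-4H-chromen-2-yl)phenyl]acetyl}oxazolidin-2-one | O=C(Cc1cc(-c2cc(=O)c3c(OCc4ccccc4)cc(OCc4ccccc4)cc3o2)ccc1OCc1ccccc1)N1[C@H](Cc2ccccc2)COC1=O | intermediate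
9 | 4-(benzyloxy)benzaldehyde | O=Cc1ccc(OCc2ccccc2)cc1 | starting material
10 | (R)-4-benzyl-3-[(2S,3R)-2-{2-(benzyloxy)-5-[5,7-bis(benzyloxy)-4-oxo-4H-chromen-2-yl]phenyl}-3-[4-(benzyloxy)phenyl]-3-(trimethylsilyloxy)propanoyl]oxazolidin-2-one | O=C([C@H]([C@@H](O[Si](C)(C)C)c1ccc(OCc2ccccc2)cc1)c1cc(-c2cc(=O)c3c(OCc4ccccc4)cc(OCc4ccccc4)cc3o2)ccc1OCc1ccccc1)N1[C@H](Cc2ccccc2)COC1=O | intermediate
11 | (R)-4-benzyl-3-[(2S,3R)-2-{2-(benzyloxy)-5-[5,7-bis(benzyloxy)-4-oxo-4H-chromen-2-yl]phenyl}-3-[4-(benzyloxy)phenyl]-3-hydroxypropanoyl]oxazolidin-2-one (formed in the flask, not isolated) | O=C([C@H]([C@@H](O)c1ccc(OCc2ccccc2)cc1)c1cc(-c2cc(=O)c3c(OCc4ccccc4)cc(OCc4ccccc4)cc3o2)ccc1OCc1ccccc1)N1[C@H](Cc2ccccc2)COC1=O | intermediate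
12 | methyl (2S,3R)-2-{2-(benzyloxy)-5-[5,7-bis(benzyloxy)-4-oxo-4H-chromen-2-yl]phenyl}-3-[4-(benzyloxy)phenyl]-3-hydroxypropanoate | COC(=O)[C@H]([C@@H](O)c1ccc(OCc2ccccc2)cc1)c1cc(-c2cc(=O)c3c(OCc4ccccc4)cc(OCc4ccccc4)cc3o2)ccc1OCc1ccccc1 | intermediate
13 | 3,5-bis(benzyloxy)phenol | Oc1cc(OCc2ccccc2)cc(OCc2ccccc2)c1 | starting material
14 | 3,5-bis(benzyloxy)phenyl N-isopropylcarbamate | CC(C)NC(=O)Oc1cc(OCc2ccccc2)cc(OCc2ccccc2)c1 | intermediate
15 | 3,5-bis(benzyloxy)phenyl N-isopropyl-N-(trimethylsilyl)carbamate (formed in the flask, not isolated) | CC(C)N(C(=O)Oc1cc(OCc2ccccc2)cc(OCc2ccccc2)c1)[Si](C)(C)C | intermediate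
16 | 2-lithio derivative of 15 (formed in the flask, not isolated) | CC(C)N(C(=O)Oc1cc(OCc2ccccc2)cc(OCc2ccccc2)c1[Li])[Si](C)(C)C | intermediate
17 | 3,5-bis(benzyloxy)-2-(trimethylsilyl)phenyl N-isopropyl-N-(trimethylsilyl)carbamate (formed in the flask, not isolated) | CC(C)N(C(=O)Oc1cc(OCc2ccccc2)cc(OCc2ccccc2)c1[Si](C)(C)C)[Si](C)(C)C | intermediate
18 | 3,5-bis(benzyloxy)-2-(trimethylsilyl)phenyl N-isopropylcarbamate | CC(C)NC(=O)Oc1cc(OCc2ccccc2)cc(OCc2ccccc2)c1[Si](C)(C)C | intermediate
19 | 3,5-bis(benzyloxy)-2-(trimethylsilyl)phenol, present as its DBU-H phenoxide (formed in the flask, not isolated) | Oc1cc(OCc2ccccc2)cc(OCc2ccccc2)c1[Si](C)(C)C | intermediate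
20 | 3,5-bis(benzyloxy)-2-(trimethylsilyl)phenyl trifluoromethanesulfonate | O=S(=O)(Oc1cc(OCc2ccccc2)cc(OCc2ccccc2)c1[Si](C)(C)C)C(F)(F)F | intermediate
21 | 3,5-bis(benzyloxy)benzyne (1,2-didehydro-3,5-bis(benzyloxy)benzene; formed in the flask, not isolated) | C1#CC(OCc2ccccc2)=CC(OCc2ccccc2)=C1 | intermediate
22 | (2R,3S)-5,7-bis(benzyloxy)-2-[4-(benzyloxy)phenyl]-3-{2-(benzyloxy)-5-[5,7-bis(benzyloxy)-4-oxo-4H-chromen-2-yl]phenyl}chroman-4-one | O=C1c2c(OCc3ccccc3)cc(OCc3ccccc3)cc2O[C@@H](c2ccc(OCc3ccccc3)cc2)[C@@H]1c1cc(-c2cc(=O)c3c(OCc4ccccc4)cc(OCc4ccccc4)cc3o2)ccc1OCc1ccccc1 | intermediate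
23 | (2R,3S)-5,7-dihydroxy-2-(4-hydroxyphenyl)-3-[2-hydroxy-5-(5,7-dihydroxy-4-oxo-4H-chromen-2-yl)phenyl]chroman-4-one | O=C1c2c(O)cc(O)cc2O[C@@H](c2ccc(O)cc2)[C@@H]1c1cc(-c2cc(=O)c3c(O)cc(O)cc3o2)ccc1O | target

Total step count: 10 steps.
Longest linear sequence: 7 steps (steps 1, 2, 3, 4, 5, 9, 10); the aryne precursor is a three-step side branch (steps 6 to 8).

Steps most likely to fail

Step 9 (the labelled step). The hydrogen-bonded alcohol may capture the aryne too slowly. That would leave room for retro-aldol cleavage of 12, for plain O–H insertion without acyl transfer, and for base-mediated ring opening and re-closure of the product enolate, which would erode enantiopurity. The fallback uses known chemistry only; it sets out from 4 (together with 1 and 9) and comes back at 22. Palladium-catalysed α-arylation of ketone 1 with bromide 4 (Pd2(dba)3, Xantphos, K3PO4, toluene, 100 °C) should give the deoxybenzoin 1-[2,4-bis(benzyloxy)-6-hydroxyphenyl]-2-{2-(benzyloxy)-5-[5,7-bis(benzyloxy)-4-oxo-4H-chromen-2-yl]phenyl}ethan-1-one F1. Piperidine-catalysed Knoevenagel condensation of F1 with aldehyde 9, followed by oxa-Michael closure (EtOH, reflux), should give the thermodynamically preferred trans-2,3-diarylchromanone as the racemate, that is 22 together with its (2S,3R)-enantiomer F2. Preparative chiral SFC should then separate 22, which rejoins the route at step 10.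

Step 3. The N-acetyl imide enolate may fragment (loss of ketene, deacylation of the auxiliary), or the more acidic product may be arylated a second time. The fallback sets out from 4 and comes back at 8; it couples a robust ester enolate first and attaches the auxiliary afterwards. Coupling of 4 with the Reformatsky reagent BrZnCH2CO2t-Bu (Pd(dba)2, P(t-Bu)3, THF, rt) should give tert-butyl 2-{2-(benzyloxy)-5-[5,7-bis(benzyloxy)-4-oxo-4H-chromen-2-yl]phenyl}acetate F3. Cleavage with TFA/CH2Cl2 at 0 °C to rt should give 2-{2-(benzyloxy)-5-[5,7-bis(benzyloxy)-4-oxo-4H-chromen-2-yl]phenyl}acetic acid F4. Pivaloyl chloride and Et3N in THF should convert F4 into the mixed pivalic anhydride F5, which is acylated onto (R)-4-benzyloxazolidin-2-one in the presence of LiCl to give 8.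

Step 5. The magnesium aldolate may undergo retro-aldol cleavage or E1cB dehydration, or methoxide may open the oxazolidinone ring instead of the exocyclic acyl group. The fallback sets out from 10 and comes back at 12; it replaces transesterification by hydroperoxide hydrolysis and neutral methylation. LiOH/H2O2 in THF/H2O at 0 °C should remove the O–SiMe3 group and the auxiliary to give (2S,3R)-2-{2-(benzyloxy)-5-[5,7-bis(benzyloxy)-4-oxo-4H-chromen-2-yl]phenyl}-3-[4-(benzyloxy)phenyl]-3-hydroxypropanoic acid F6. Esterification of F6 with TMSCHN2 in MeOH/toluene at 0 °C should give 12 without exposing the aldol to base.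

Further compounds
F1 | step 9 | 1-[2,4-bis(benzyloxy)-6-hydroxyphenyl]-2-{2-(benzyloxy)-5-[5,7-bis(benzyloxy)-4-oxo-4H-chromen-2-yl]phenyl}ethan-1-one | O=C(Cc1cc(-c2cc(=O)c3c(OCc4ccccc4)cc(OCc4ccccc4)cc3o2)ccc1OCc1ccccc1)c1c(O)cc(OCc2ccccc2)cc1OCc1ccccc1
F2 | step 9 | (2S,3R)-5,7-bis(benzyloxy)-2-[4-(benzyloxy)phenyl]-3-{2-(benzyloxy)-5-[5,7-bis(benzyloxy)-4-oxo-4H-chromen-2-yl]phenyl}chroman-4-one (enantiomer of 22) | O=C1c2c(OCc3ccccc3)cc(OCc3ccccc3)cc2O[C@H](c2ccc(OCc3ccccc3)cc2)[C@H]1c1cc(-c2cc(=O)c3c(OCc4ccccc4)cc(OCc4ccccc4)cc3o2)ccc1OCc1ccccc1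
F3 | step 3 | tert-butyl 2-{2-(benzyloxy)-5-[5,7-bis(benzyloxy)-4-oxo-4H-chromen-2-yl]phenyl}acetate | CC(C)(C)OC(=O)Cc1cc(-c2cc(=O)c3c(OCc4ccccc4)cc(OCc4ccccc4)cc3o2)ccc1OCc1ccccc1
F4 | step 3 | 2-{2-(benzyloxy)-5-[5,7-bis(benzyloxy)-4-oxo-4H-chromen-2-yl]phenyl}acetic acid | OC(=O)Cc1cc(-c2cc(=O)c3c(OCc4ccccc4)cc(OCc4ccccc4)cc3o2)ccc1OCc1ccccc1
F5 | step 3 | 2-{2-(benzyloxy)-5-[5,7-bis(benzyloxy)-4-oxo-4H-chromen-2-yl]phenyl}acetic pivalic anhydride | CC(C)(C)C(=O)OC(=O)Cc1cc(-c2cc(=O)c3c(OCc4ccccc4)cc(OCc4ccccc4)cc3o2)ccc1OCc1ccccc1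
F6 | step 5 | (2S,3R)-2-{2-(benzyloxy)-5-[5,7-bis(benzyloxy)-4-oxo-4H-chromen-2-yl]phenyl}-3-[4-(benzyloxy)phenyl]-3-hydroxypropanoic acid | OC(=O)[C@H]([C@@H](O)c1ccc(OCc2ccccc2)cc1)c1cc(-c2cc(=O)c3c(OCc4ccccc4)cc(OCc4ccccc4)cc3o2)ccc1OCc1ccccc1
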